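**Retrosynthetic overview**
- Target ⇒ double aromatic Claisen rearrangement of the 7,4'-bis(1,1-dimethylallyl) ether of (2R,3R)-garbanzol; both prenyl groups (C8, C3') go in last.
- Garbanzol ⇒ O1–C2 disconnection: anodic dehydrogenative oxa-cyclization of (R)-α,2',4',4-tetrahydroxydihydrochalcone through a p-quinone methide; C2 is set trans to C3.
- Dihydrochalcone ⇒ C4–C4a disconnection: aryllithium from MOM-protected 4-bromoresorcinol plus the Weinreb amide of (R)-4-hydroxyphenyllactic acid.
- (R)-4-Hydroxyphenyllactic acid ⇒ D-tyrosine (diazotization with retention); this stereocentre becomes C3.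
- Ring order: A and B rings are purchased; the pyranone C ring is closed in the electrochemical step.

Assumption: D-tyrosine (a bulk catalogue amino acid) is taken as an inexpensive commercial chiral starting material; it is the only source of chirality in the route.

**Step 1**
Reactants: 1, D-tyrosine [(R)-2-amino-3-(4-hydroxyphenyl)propanoic acid]
Product: 2, (R)-2-hydroxy-3-(4-hydroxyphenyl)propanoic acid
Conditions: NaNO2 (slow addition), 1 M aq H2SO4, 0 °C → rt
Reagents that add atoms: water, O
Why: Diazotization of the α-amino acid with displacement of N2 through the α-lactone (double inversion) gives net retention, so the (R)-amino acid gives the (R)-hydroxy acid that becomes C3.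

**Step 2**
Reactants: 2, (R)-2-hydroxy-3-(4-hydroxyphenyl)propanoic acid
Product: 3, (R)-2-hydroxy-3-(4-hydroxyphenyl)-N-methoxy-N-methylpropanamide
Conditions: MeNH(OMe)·HCl, EDC·HCl, HOBt, NMM, DMF, 0 °C → rt
Reagents that add atoms: N,O-dimethylhydroxylamine hydrochloride, CNOC.Cl
Why: Carbodiimide amidation (Weinreb amide formation) in which the amine outcompetes the free OH groups; an α-hydroxy acid has no oxazolone pathway, so the stereocentre is retained.

**Step 3**
Reactants: 3, the Weinreb amide
Product: 4, (R)-2-(tert-butyldimethylsilyloxy)-3-[4-(tert-butyldimethylsilyloxy)phenyl]-N-methoxy-N-methylpropanamide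
Conditions: TBSCl (2.5 equiv), imidazole, DMF, rt
Reagents that add atoms: tert-butyldimethylsilyl chloride, CC(C)(C)[Si](C)(C)Cl
Why: Standard silylation masks both acidic OH groups before the organolithium step; the stereocentre is untouched.

**Step 4**
Reactants: 5, 4-bromoresorcinol (4-bromobenzene-1,3-diol)
Product: 6, 1-bromo-2,4-bis(methoxymethoxy)benzene
Conditions: MOMCl (2.6 equiv), i-Pr2NEt, CH2Cl2, 0 °C → rt
Reagents that add atoms: chloromethyl methyl ether, COCCl
Why: Phenol O-alkylation (acetal protection); MOM ethers survive aryllithium formation, whereas ortho-silyl ethers would undergo retro-Brook migration.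

**Step 5**
Reactants: 6, 1-bromo-2,4-bis(methoxymethoxy)benzene (1.3 equiv); 4, the bis-TBS Weinreb amide (1.0 equiv)
Product: 7, (R)-1-[2,4-bis(methoxymethoxy)phenyl]-2-(tert-butyldimethylsilyloxy)-3-[4-(tert-butyldimethylsilyloxy)phenyl]propan-1-one
Conditions: 6, n-BuLi, THF, −78 °C, 20 min; then 4, −78 → −30 °C; aq NH4Cl
Reagents that add atoms: none
Why: Br/Li exchange followed by Weinreb ketone synthesis; the chelated tetrahedral intermediate prevents over-addition and the α-silyloxy stereocentre is not enolized at −78 °C.

**Step 6**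
Reactants: 7, the fully protected ketone
Product: 8, (R)-1-(2,4-dihydroxyphenyl)-2-hydroxy-3-(4-hydroxyphenyl)propan-1-one
Conditions: HCl (ca. 1.5 M, from AcCl) in MeOH, 0 → 35 °C
Reagents that add atoms: none
Why: Acid methanolysis removes both MOM acetals and both TBS ethers in one operation; no prenyl groups are present yet and the low temperature limits acid enolization of the α-ketol (ee checked by chiral HPLC).

**Step 7**
Reactants: 8, the (R)-α-hydroxydihydrochalcone
Product: 9, (2R,3R)-3,7-dihydroxy-2-(4-hydroxyphenyl)chroman-4-one [(2R,3R)-garbanzol; 2,3-trans]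
Conditions: divided cell, carbon-felt anode, Pt cathode; anolyte 8 (0.03 M), DDQ (10 mol %), LiClO4 (0.1 M), MeCN/HFIP 4:1, 4 Å MS; catholyte LiClO4, MeCN/AcOH; 2 mA cm−2, 2.1 F mol−1, rt; then 2 h without current
Reagents that add atoms: none
Why: Proposed new method: a DDQ-mediated anodic dehydrogenative oxa-cyclization in which anodically regenerated DDQ takes 2e−/2H+ from the benzylic CH2 para to the free B-ring phenol to give a p-quinone methide, the carbonyl-chelated 2'-OH adds 1,6 (6-exo) to form O1–C2 and close the pyranone, and C2 is set trans to the tyrosine-derived C3–OH because the chair-like closure puts both substituents equatorial and the C2–O1 bond is reversible through the quinone methide in HFIP (thermodynamic 2R,3R isomer); the closest known reactions are DDQ oxidation of 4-alkylphenols to p-quinone methides, anodic recycling of DDQ, and oxidative cyclization of 2'-hydroxydihydrochalcones to flavanones, none shown electrochemically on an α-hydroxylated substrate with diastereocontrol.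

**Step 8**
Reactants: 10, 2-methylbut-3-en-2-ol
Product: 11, tert-butyl (2-methylbut-3-en-2-yl) carbonate
Conditions: n-BuLi, THF, 0 °C; then Boc2O, 0 °C → rt
Reagents that add atoms: di-tert-butyl dicarbonate, CC(C)(C)OC(=O)OC(=O)OC(C)(C)C
Why: Acylation of the lithium alkoxide gives the tertiary allylic carbonate needed for π-allyl chemistry.

**Step 9**
Reactants: 9, (2R,3R)-garbanzol; 11, tert-butyl (2-methylbut-3-en-2-yl) carbonate (3 equiv)
Product: 12, (2R,3R)-3-hydroxy-7-[(2-methylbut-3-en-2-yl)oxy]-2-{4-[(2-methylbut-3-en-2-yl)oxy]phenyl}chroman-4-one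
Conditions: Pd(PPh3)4 (5 mol %), 4 Å MS, THF, 0 °C
Reagents that add atoms: none beyond 11
Why: Decarboxylative Tsuji–Trost O-allylation in which each phenoxide attacks the more substituted terminus of the 1,1-dimethyl-π-allyl palladium (kinetic tertiary ether at low temperature); the aliphatic 3-OH is not acidic enough to react and the mild conditions leave C2/C3 intact.

**Step 10**
Reactants: 12, the bis(1,1-dimethylallyl) ether
Product: 13, 3-hydroxyglabrol [(2R,3R)-3,7-dihydroxy-2-[4-hydroxy-3-(3-methylbut-2-enyl)phenyl]-8-(3-methylbut-2-enyl)chroman-4-one]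
Conditions: Eu(fod)3 (10 mol %), PhMe, 85 °C, Ar
Reagents that add atoms: none
Why: Double aromatic Claisen ([3,3]) rearrangement turns each 1,1-dimethylallyl ether into a linear prenyl group ortho to its phenol (B ring: equivalent ortho sites; A ring: C8, the usual site for 7-O-allyl chroman-4-ones and coumarins lacking a 5-substituent); no stereocentre is involved and the trans arrangement is the stable one.

**Compound list**
1 | D-tyrosine | N[C@H](Cc1ccc(O)cc1)C(=O)O | starting material
2 | (R)-2-hydroxy-3-(4-hydroxyphenyl)propanoic acid | O[C@H](Cc1ccc(O)cc1)C(=O)O | intermediate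
3 | (R)-2-hydroxy-3-(4-hydroxyphenyl)-N-methoxy-N-methylpropanamide | O[C@H](Cc1ccc(O)cc1)C(=O)N(C)OC | intermediate
4 | (R)-2-(TBS-oxy)-3-[4-(TBS-oxy)phenyl]-N-methoxy-N-methylpropanamide | CC(C)(C)[Si](C)(C)O[C@H](Cc1ccc(O[Si](C)(C)C(C)(C)C)cc1)C(=O)N(C)OC | intermediate
5 | 4-bromoresorcinol | Oc1ccc(Br)c(O)c1 | starting material
6 | 1-bromo-2,4-bis(methoxymethoxy)benzene | COCOc1ccc(Br)c(OCOC)c1 | intermediate
7 | (R)-1-[2,4-bis(methoxymethoxy)phenyl]-2-(TBS-oxy)-3-[4-(TBS-oxy)phenyl]propan-1-one | CC(C)(C)[Si](C)(C)O[C@H](Cc1ccc(O[Si](C)(C)C(C)(C)C)cc1)C(=O)c1ccc(OCOC)cc1OCOC | intermediate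
8 | (R)-1-(2,4-dihydroxyphenyl)-2-hydroxy-3-(4-hydroxyphenyl)propan-1-one | O[C@H](Cc1ccc(O)cc1)C(=O)c1ccc(O)cc1O | intermediate
9 | (2R,3R)-3,7-dihydroxy-2-(4-hydroxyphenyl)chroman-4-one (garbanzol) | Oc1ccc(cc1)[C@H]2Oc3cc(O)ccc3C(=O)[C@@H]2O | intermediate
10 | 2-methylbut-3-en-2-ol | C=CC(C)(C)O | starting material
11 | tert-butyl (2-methylbut-3-en-2-yl) carbonate | C=CC(C)(C)OC(=O)OC(C)(C)C | intermediate
12 | (2R,3R)-3-hydroxy-7-[(2-methylbut-3-en-2-yl)oxy]-2-{4-[(2-methylbut-3-en-2-yl)oxy]phenyl}chroman-4-one | C=CC(C)(C)Oc1ccc(cc1)[C@H]2Oc3cc(OC(C)(C)C=C)ccc3C(=O)[C@@H]2O | intermediate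
13 | 3-hydroxyglabrol | CC(C)=CCc1cc([C@H]2Oc3c(ccc(O)c3CC=C(C)C)C(=O)[C@@H]2O)ccc1O | target

**Total step count:** 10 (9 if carbonate 11 is purchased).
**Longest linear sequence:** 8 steps (1 → 2 → 3 → 4 → 7 → 8 → 9 → 12 → 13).

**Three steps most likely to fail**
1. Step 7 (proposed new electrochemical cyclization). Risks are over-oxidation to the flavonol, phenoxyl coupling, and tautomerization of the quinone methide to the α-diketone. Fallback with known chemistry: peracetylate 8, brominate the benzylic CH2 with NBS/AIBN (Wohl–Ziegler), then acidic methanolysis so the freed 2'-OH displaces the benzylic bromide (SN1/quinone methide) to the thermodynamic trans flavanonol.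
2. Step 10 (double Claisen). Risks are C6 versus C8 migration on the A ring and loss of isoprene. Fallback: install the A-ring prenyl before ketone formation by directed ortho-metalation of 1,3-bis(methoxymethoxy)benzene at C2 (n-BuLi, prenyl bromide), lithiate C4 and add to 4, so only the B ring needs the late tert-prenylation/Claisen, which has no regiochemical choice.
3. Step 9 (Pd O-tert-prenylation). Risks are branched versus linear ether selectivity, especially for the acidic 7-OH, and base sensitivity of the flavanonol. Fallback: Cu-catalyzed propargylation with 3-chloro-3-methylbut-1-yne (via a Cu-allenylidene, which gives only the tertiary ether), then Lindlar semihydrogenation to 12.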